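Late in the earlier runs both products stood still, so I began at the end of the flask and turned the question round: for other capture product to lead target at 50 min, their ratio r (other capture product over target) would have to pass one.

| flask | substrate | first nucleophile | second nucleophile | remark | time |
|---|---|---|---|---|---|
| cedar | 0.50 M | 0.60 equiv | 1.3 equiv | run made earlier |  |
| ash | 0.50 M | 0.90 equiv | 1.3 equiv | run made earlier |  |
| alder | 1 M | 1.2 equiv | 1.3 equiv | run made earlier |  |
| flask | 0.50 M | 1.20 equiv | 1.30 equiv |  | 50 min |

- cedar (time / min: other capture product / %, target / %): 8.00: 2.7, 34.5; 15.0: 2.4, 39.1; 25.0: 1.9, 40.2; 30.0: 2.3, 40.6; 40.0: 2.1, 40.5; 50.0: 2.2, 40.4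
- ash (time / min: other capture product / %, target / %): 3.00: 1.3, 26.8; 10.0: 2.1, 47.8; 20.0: 1.8, 52.2; 25.0: 1.5, 52.9; 40.0: 1.7, 53.1; 50.0: 1.7, 53.2
- alder (time / min: other capture product / %, target / %): 10.0: 2.2, 65.3; 20.0: 1.8, 72.7; 30.0: 1.7, 74.1; 40.0: 2.1, 73.7; 50.0: 1.5, 74.3

(standard deviation of a reading: 0.3 percentage points)

- what is said of target includes crystals
- crystals is a solid; its amount is given per volume of the solution
- the analysis behind the earlier runs scatters by 0.3 percentage points, standard deviation
- steps under discussion: crystals <-> target; first nucleophile + intermediate -> target; second nucleophile -> decomposed reagent; substrate -> intermediate; second nucleophile + intermediate -> other capture product; intermediate -> solvolysis product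

- ratio of other capture product to target at 20 s
- ratio of other capture product to target at 4.0 min
- ratio of other capture product to target at 50 min
- which of other capture product and target there is more of at 50 min

I read r from the last 3 readings of each run. Both nucleophiles take the same intermediate, so I multiplied r by the equivalents of first over second nucleophile. Cedar gave 0.0251, ash 0.0213 and alder 0.0220, a spread that the scatter of 0.3 percentage points allows on readings this small. Their mean, 0.0228, I called σ: the late r per unit ratio of second to first nucleophile charged, a selectivity factor for the whole run.

For the flask, with 1.30 equiv of second and 1.20 equiv of first nucleophile, σ gave r = 0.0247, well below one. It would have to grow by a factor of 40.5, so I committed to target. In ash, the readings at 3.00 min gave r = 0.0485, above the late reading of 0.0308, so I expected the flask's earlier ratios to stand higher too.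

The forecast gave 0.04, 0.032 and 0.024 at the three asked times, against my 0.0247 for the end, and it named target. Its ground for other capture product was that "Other capture product plateaus early".

The flask gave 0.0517 at 20 s, 0.0351 at 4.0 min and 0.0233 at 50 min, the last against the 0.0247 I had reckoned from σ, with target at 61.8% and other capture product at 1.44%.

    crystals ⇌ target, rate k1*(cs1 - [target]) while solid is left; crystals form when [target] > cs1 (solubility = 0.0910 M, k = 0.550 s⁻¹)
    first nucleophile + intermediate → target (k = 1.30 M⁻¹ s⁻¹)
    second nucleophile → decomposed reagent (k = 0.00630 s⁻¹)
    substrate → intermediate (k = 0.00340 s⁻¹)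
    second nucleophile + intermediate → other capture product (k = 0.0650 M⁻¹ s⁻¹)
    intermediate → solvolysis product (k = 0.330 s⁻¹)

In the flask, half of the decomposition of second nucleophile up to 50 min was done by 1.82 min, and 14.8% of its charge stood at 5.00 min, while other capture product stood at 1.44% at 15.0 min. The step from first nucleophile and intermediate to target had 88% of its turnover up to 50 min behind it at 10.0 min. With σ = 0.0228, a neighbouring flask charged with 0.520 equiv of second nucleophile reckons to 0.00988, and it ended at r = 0.00938.

The runs are simulated from invented constants, noise included.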